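**Plan**

- Retrosynthesis: the C9'=C10' double bond of the side chain is cut first (Julia–Kocienski, sulfone on the ring fragment, (2E,4E)-hepta-2,4-dienal as partner). Then the two ring bonds C4–C5 and O2–C3 of the 1,2-dioxolane are cut together.
- Enabling feature: in the ring O1–O2–C3–C4–C5, the atoms C4 and C3 with the C3 methyl and the two-carbon arm are the five carbons of isoprenol. C5 with its methyl and long chain is a methyl ketone at the peroxyketal oxidation level, and O1–O2 come from ozone.
- Forward: a C4 + C8 Grignard coupling gives the chain alkene; ozonolysis in methanol and O-silylation give the silylperoxy ketal. The only ring is closed by SnCl4-promoted annulation with silylated isoprenol. The chloride terminus then becomes the PT-sulfone (PT = 1-phenyl-1H-tetrazol-5-yl), the triene is completed, and the arm is oxidised to the acid last.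
- Stereochemistry: C3 and C5 are both created in the annulation without absolute control. The trans racemate (ring methyls on opposite faces) is separated and then resolved on a chiral stationary phase. Two E double bonds come from the dienal and the third from the Julia–Kocienski step.

Key step: step 5

Remarks on the chemistry: the target is (3S,5R) with the two ring methyl groups trans. Intermediates with a CH2CH2O arm are (3R,5R); the C3 descriptor changes to S at the aldehyde and acid level only because the CIP priorities change, not the configuration. Compounds 5 and 6 are racemic at the peroxyketal carbon, which is of no consequence. For racemates, one enantiomer is drawn in the SMILES.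

**Route**

Step 1
Reactants: 1 1-bromo-8-chlorooctane; 2 2-methylallylmagnesium chloride
Product: 3 11-chloro-2-methylundec-1-ene
Conditions: Li2CuCl4 (3 mol %), THF, −20 → 0 °C
Reagents that add atoms: none
Why: Copper-catalysed Grignard–alkyl halide cross-coupling (Kochi type), in which the allylic Grignard displaces the primary bromide much faster than the chloride, so the chloride is kept as the later handle for the sulfone.

Step 2
Reactants: 3 11-chloro-2-methylundec-1-ene
Product: 5 11-chloro-2-methoxyundecan-2-yl hydroperoxide, via carbonyl oxide 4 (not isolated)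
Conditions: O3, CH2Cl2/MeOH, −78 °C; N2 purge, no reductive work-up
Reagents that add atoms: ozone, [O-][O+]=O; methanol, CO
Why: Ozonolysis with Criegee trapping: the primary ozonide of a 1,1-disubstituted alkene cleaves to formaldehyde and the ketone oxide 4, which methanol captures as the methoxy hydroperoxide, while the primary chloride is inert.

Step 3
Reactants: 5 11-chloro-2-methoxyundecan-2-yl hydroperoxide
Product: 6 [(11-chloro-2-methoxyundecan-2-yl)peroxy]triethylsilane
Conditions: Et3SiCl, imidazole, DMF, 0 °C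
Reagents that add atoms: chlorotriethylsilane, CC[Si](Cl)(CC)CC
Why: Imidazole-promoted O-silylation of the hydroperoxide (same reactivity as an alcohol) under basic conditions, which spares the acid-labile peroxyketal and installs the silyl group that later leaves in the ring closure.

Step 4
Reactants: 7 3-methylbut-3-en-1-ol
Product: 8 tert-butyl[(3-methylbut-3-en-1-yl)oxy]diphenylsilane
Conditions: t-BuPh2SiCl, imidazole, CH2Cl2, 0 °C → rt
Reagents that add atoms: tert-butyl(chloro)diphenylsilane, CC(C)(C)[Si](Cl)(c1ccccc1)c1ccccc1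
Why: Standard silyl ether formation at a primary alcohol; the bulky silyl ether should survive SnCl4 at −78 °C, H2O2 and KN(SiMe3)2 and is removed later by fluoride.

Step 5
Reactants: 6 [(11-chloro-2-methoxyundecan-2-yl)peroxy]triethylsilane; 8 tert-butyl[(3-methylbut-3-en-1-yl)oxy]diphenylsilane
Product: 11 rac-tert-butyl{2-[(3R,5R)-5-(9-chlorononyl)-3,5-dimethyl-1,2-dioxolan-3-yl]ethoxy}diphenylsilane (trans racemate), via silylperoxycarbenium ion 9 (not isolated), via tertiary carbocation 10 (not isolated)
Conditions: SnCl4 (1.1 equiv), 8 (2 equiv), CH2Cl2, −78 °C; aq. NaHCO3; SiO2 chromatography (preparative HPLC if needed) to separate trans from cis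
Reagents that add atoms: none
Why: SnCl4 removes methoxide from 6 to give the silylperoxycarbenium ion 9; the CH2 terminus of alkene 8 adds to its carbon (C4–C5 bond, Prins-type), and the tertiary C3 cation 10 is captured by the silyl-bearing peroxide oxygen (O2–C3 bond) with loss of the triethylsilyl group as Et3SiOMe. The closest known reaction type is the SnCl4-promoted annulation of triethylsilylperoxy ketals with alkenes to 1,2-dioxolanes, a stepwise cationic (3+2) process. The single ring closes by polar collapse of an oxygen onto a carbocation, with the C–O–O unit supplied by 6 and two carbons by 8. C5 is formed when the planar ion 9 is attacked and is racemic; C3 is formed in the ring closure, where the bias between methyl and chain at C5 is expected to be weak, so cis and trans isomers should both form and the trans racemate is isolated by chromatography. The step needs regioselectivity, which the 1,1-disubstitution of 8 secures because only the tertiary cation is reasonable. It also needs ionisation of the ketal in preference to Hock-type O–O cleavage, which is favoured by the two alkyl groups on 9, the low temperature, and the inertness of the primary chloride and the silyl ether.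

Step 6
Reactants: 11 rac-tert-butyl{2-[(3R,5R)-5-(9-chlorononyl)-3,5-dimethyl-1,2-dioxolan-3-yl]ethoxy}diphenylsilane
Product: 12 tert-butyl{2-[(3R,5R)-5-(9-chlorononyl)-3,5-dimethyl-1,2-dioxolan-3-yl]ethoxy}diphenylsilane (single enantiomer)
Conditions: preparative HPLC on cellulose tris(3,5-dimethylphenylcarbamate)/silica, hexane/i-PrOH, 25 °C
Reagents that add atoms: none
Why: Chromatographic resolution on a chiral stationary phase separates the two enantiomers without any bond change, the diphenylsilyl ether next to C3 giving π-contact and UV detection; the (3R,5R) antipode would be identified by anomalous-dispersion X-ray analysis of a crystalline derivative (chlorine as heavy atom) or by carrying both antipodes to 20 on small scale and comparing the sign of rotation with the natural acid.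

Step 7
Reactants: 12 tert-butyl{2-[(3R,5R)-5-(9-chlorononyl)-3,5-dimethyl-1,2-dioxolan-3-yl]ethoxy}diphenylsilane
Product: 13 5-({9-[(3R,5R)-5-{2-[(tert-butyldiphenylsilyl)oxy]ethyl}-3,5-dimethyl-1,2-dioxolan-3-yl]nonyl}sulfanyl)-1-phenyl-1H-tetrazole
Conditions: 1-phenyl-1H-tetrazole-5-thiol, K2CO3, NaI (cat.), DMF, 60 °C
Reagents that add atoms: 1-phenyl-1H-tetrazole-5-thiol, Sc1nnnn1-c1ccccc1
Why: Iodide-assisted SN2 thioetherification (Finkelstein catalysis) of the primary chloride by the soft tetrazolethiolate; the tetrasubstituted dioxolane has no ring C–H next to oxygen and should tolerate weak base and mild heating.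

Step 8
Reactants: 13 5-({9-[(3R,5R)-5-{2-[(tert-butyldiphenylsilyl)oxy]ethyl}-3,5-dimethyl-1,2-dioxolan-3-yl]nonyl}sulfanyl)-1-phenyl-1H-tetrazole
Product: 14 5-({9-[(3R,5R)-5-{2-[(tert-butyldiphenylsilyl)oxy]ethyl}-3,5-dimethyl-1,2-dioxolan-3-yl]nonyl}sulfonyl)-1-phenyl-1H-tetrazole
Conditions: (NH4)6Mo7O24·4H2O (cat.), 30% H2O2, EtOH/THF, 0 °C → rt
Reagents that add atoms: hydrogen peroxide, OO
Why: Molybdate-catalysed H2O2 oxidation of a sulfide to the sulfone, a standard route to PT-sulfones, to which a di-tert-alkyl peroxide and a silyl ether are inert.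

Step 9
Reactants: 14 5-({9-[(3R,5R)-5-{2-[(tert-butyldiphenylsilyl)oxy]ethyl}-3,5-dimethyl-1,2-dioxolan-3-yl]nonyl}sulfonyl)-1-phenyl-1H-tetrazole; 15 (2E,4E)-hepta-2,4-dienal
Product: 17 tert-butyl{2-[(3R,5R)-5-[(9E,11E,13E)-hexadeca-9,11,13-trien-1-yl]-3,5-dimethyl-1,2-dioxolan-3-yl]ethoxy}diphenylsilane, via potassium α-sulfonyl carbanion 16 (not isolated)
Conditions: KN(SiMe3)2 (1.05 equiv), DME, −55 °C; then 15; → rt
Reagents that add atoms: none
Why: Julia–Kocienski olefination: the premetalated PT-sulfone adds to the aldehyde, and Smiles rearrangement with loss of SO2 and tetrazolate gives the alkene, E-selective with potassium in DME and further favoured by the conjugated aldehyde; premetalation avoids vinylogous enolisation of 15, and the ring carbons carry no hydrogen, so base cannot fragment the peroxide.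

Step 10
Reactants: 17 tert-butyl{2-[(3R,5R)-5-[(9E,11E,13E)-hexadeca-9,11,13-trien-1-yl]-3,5-dimethyl-1,2-dioxolan-3-yl]ethoxy}diphenylsilane
Product: 18 2-[(3R,5R)-5-[(9E,11E,13E)-hexadeca-9,11,13-trien-1-yl]-3,5-dimethyl-1,2-dioxolan-3-yl]ethan-1-ol
Conditions: Bu4NF, THF, 0 °C → rt
Reagents that add atoms: none
Why: Fluoride-driven cleavage of the silyl ether (desilylation through the strong Si–F bond), which should affect neither the peroxide nor the triene.

Step 11
Reactants: 18 2-[(3R,5R)-5-[(9E,11E,13E)-hexadeca-9,11,13-trien-1-yl]-3,5-dimethyl-1,2-dioxolan-3-yl]ethan-1-ol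
Product: 19 2-[(3S,5R)-5-[(9E,11E,13E)-hexadeca-9,11,13-trien-1-yl]-3,5-dimethyl-1,2-dioxolan-3-yl]acetaldehyde
Conditions: Dess–Martin periodinane, NaHCO3, CH2Cl2, 0 °C; used at once
Reagents that add atoms: none
Why: Dess–Martin oxidation of a primary alcohol under buffered conditions stops at the aldehyde and leaves the triene and peroxide alone; the β-peroxy aldehyde is taken on directly to avoid base-induced β-elimination.

Step 12
Reactants: 19 2-[(3S,5R)-5-[(9E,11E,13E)-hexadeca-9,11,13-trien-1-yl]-3,5-dimethyl-1,2-dioxolan-3-yl]acetaldehyde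
Product: 20 2-[(3S,5R)-5-[(9E,11E,13E)-hexadeca-9,11,13-trien-1-yl]-3,5-dimethyl-1,2-dioxolan-3-yl]acetic acid
Conditions: NaClO2, NaH2PO4, 2-methylbut-2-ene (excess), t-BuOH/H2O, 0 °C → rt
Reagents that add atoms: sodium chlorite, [Na+].[O-]Cl=O
Why: Pinnick oxidation: chlorous acid converts the aldehyde to the acid at about pH 4, and the large excess of 2-methylbut-2-ene scavenges HOCl so that the conjugated triene is not chlorinated.

**Compound list**

1 | 1-bromo-8-chlorooctane | ClCCCCCCCCBr | starting material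
2 | 2-methylallylmagnesium chloride (CH2=C(CH3)CH2MgCl, THF solution) | C=C(C)C[Mg]Cl | starting material
3 | 11-chloro-2-methylundec-1-ene | C=C(C)CCCCCCCCCCl | intermediate
4 | 11-chloroundecan-2-one O-oxide (carbonyl oxide, not isolated) | CC(CCCCCCCCCCl)=[O+][O-] | intermediate
5 | 11-chloro-2-methoxyundecan-2-yl hydroperoxide (racemic) | COC(C)(CCCCCCCCCCl)OO | intermediate
6 | [(11-chloro-2-methoxyundecan-2-yl)peroxy]triethylsilane (racemic) | CC[Si](CC)(CC)OOC(C)(OC)CCCCCCCCCCl | intermediate
7 | 3-methylbut-3-en-1-ol | C=C(C)CCO | starting material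
8 | tert-butyl[(3-methylbut-3-en-1-yl)oxy]diphenylsilane | C=C(C)CCO[Si](c1ccccc1)(c1ccccc1)C(C)(C)C | intermediate
9 | (11-chloroundecan-2-ylidene)[(triethylsilyl)oxy]oxonium (silylperoxycarbenium ion, not isolated) | CC(CCCCCCCCCCl)=[O+]O[Si](CC)(CC)CC | intermediate
10 | 1-[(tert-butyldiphenylsilyl)oxy]-14-chloro-3,5-dimethyl-5-[(triethylsilyl)peroxy]tetradecan-3-ylium (tertiary carbocation, not isolated) | CC[Si](CC)(CC)OOC(C)(CCCCCCCCCCl)C[C+](C)CCO[Si](c1ccccc1)(c1ccccc1)C(C)(C)C | intermediate
11 | rac-tert-butyl{2-[(3R,5R)-5-(9-chlorononyl)-3,5-dimethyl-1,2-dioxolan-3-yl]ethoxy}diphenylsilane (trans racemate, one enantiomer drawn) | ClCCCCCCCCC[C@]1(C)C[C@@](C)(CCO[Si](c2ccccc2)(c2ccccc2)C(C)(C)C)OO1 | intermediate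
12 | tert-butyl{2-[(3R,5R)-5-(9-chlorononyl)-3,5-dimethyl-1,2-dioxolan-3-yl]ethoxy}diphenylsilane (single enantiomer) | ClCCCCCCCCC[C@]1(C)C[C@@](C)(CCO[Si](c2ccccc2)(c2ccccc2)C(C)(C)C)OO1 | intermediate
13 | 5-({9-[(3R,5R)-5-{2-[(tert-butyldiphenylsilyl)oxy]ethyl}-3,5-dimethyl-1,2-dioxolan-3-yl]nonyl}sulfanyl)-1-phenyl-1H-tetrazole | c1ccccc1-n1nnnc1SCCCCCCCCC[C@]2(C)C[C@@](C)(CCO[Si](c3ccccc3)(c3ccccc3)C(C)(C)C)OO2 | intermediate
14 | 5-({9-[(3R,5R)-5-{2-[(tert-butyldiphenylsilyl)oxy]ethyl}-3,5-dimethyl-1,2-dioxolan-3-yl]nonyl}sulfonyl)-1-phenyl-1H-tetrazole | c1ccccc1-n1nnnc1S(=O)(=O)CCCCCCCCC[C@]2(C)C[C@@](C)(CCO[Si](c3ccccc3)(c3ccccc3)C(C)(C)C)OO2 | intermediate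
15 | (2E,4E)-hepta-2,4-dienal | CC/C=C/C=C/C=O | starting material
16 | potassium salt of the α-sulfonyl carbanion of 14 (not isolated) | [K+].c1ccccc1-n1nnnc1S(=O)(=O)[CH-]CCCCCCCC[C@]2(C)C[C@@](C)(CCO[Si](c3ccccc3)(c3ccccc3)C(C)(C)C)OO2 | intermediate
17 | tert-butyl{2-[(3R,5R)-5-[(9E,11E,13E)-hexadeca-9,11,13-trien-1-yl]-3,5-dimethyl-1,2-dioxolan-3-yl]ethoxy}diphenylsilane | CC/C=C/C=C/C=C/CCCCCCCC[C@]1(C)C[C@@](C)(CCO[Si](c2ccccc2)(c2ccccc2)C(C)(C)C)OO1 | intermediate
18 | 2-[(3R,5R)-5-[(9E,11E,13E)-hexadeca-9,11,13-trien-1-yl]-3,5-dimethyl-1,2-dioxolan-3-yl]ethan-1-ol | CC/C=C/C=C/C=C/CCCCCCCC[C@]1(C)C[C@@](C)(CCO)OO1 | intermediate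
19 | 2-[(3S,5R)-5-[(9E,11E,13E)-hexadeca-9,11,13-trien-1-yl]-3,5-dimethyl-1,2-dioxolan-3-yl]acetaldehyde | CC/C=C/C=C/C=C/CCCCCCCC[C@]1(C)C[C@@](C)(CC=O)OO1 | intermediate
20 | 2-[(3S,5R)-5-[(9E,11E,13E)-hexadeca-9,11,13-trien-1-yl]-3,5-dimethyl-1,2-dioxolan-3-yl]acetic acid | CC/C=C/C=C/C=C/CCCCCCCC[C@]1(C)C[C@@](C)(CC(=O)O)OO1 | target

**Step count**

Total: 12 steps (11 reactions and one chromatographic resolution, step 6).
Longest linear sequence: 11 steps (steps 1, 2, 3, 5–12, from 1-bromo-8-chlorooctane); step 4 is a one-step side branch.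

**Steps most likely to fail**

Step 5. The ring closure may show no useful facial bias, so the trans isomer could be the minor and poorly separable component; the tertiary cation may also be lost to chloride capture or proton loss. The fallback sets out from 6 and comes back at 11, building the two quaternary centres in separate steps. 6 is treated with 2-(trimethylsilyloxy)propene and SnCl4 in CH2Cl2 at −78 °C (Mukaiyama-type addition of an enol silane to the peroxycarbenium ion) to give 13-chloro-4-methyl-4-[(triethylsilyl)peroxy]tridecan-2-one F1. TsOH in methanol removes the silyl group, and the β-hydroperoxy ketone closes to 5-(9-chlorononyl)-3,5-dimethyl-1,2-dioxolan-3-ol F2, which is ketalised in the same medium to 5-(9-chlorononyl)-3-methoxy-3,5-dimethyl-1,2-dioxolane F3. TiCl4 and tert-butyl[(1-methoxyvinyl)oxy]dimethylsilane then replace the methoxy group through the cyclic peroxycarbenium ion. The ketene acetal is expected to approach C3 anti to the larger C5 substituent and give rac-methyl 2-[(3S,5R)-5-(9-chlorononyl)-3,5-dimethyl-1,2-dioxolan-3-yl]acetate F4. LiBH4 in THF reduces the ester to rac-2-[(3R,5R)-5-(9-chlorononyl)-3,5-dimethyl-1,2-dioxolan-3-yl]ethan-1-ol F5, and silylation with t-BuPh2SiCl and imidazole returns 11.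

Step 6. Chiral recognition may be too weak for a lipophilic, flexible molecule whose stereocentres carry no polar group, so a preparative baseline separation may not be reached. The fallback sets out from 11 and comes back at 12, using covalent diastereomers. Bu4NF removes the silyl group to give rac-2-[(3R,5R)-5-(9-chlorononyl)-3,5-dimethyl-1,2-dioxolan-3-yl]ethan-1-ol F6, which is esterified with (2S)-2-methoxy-2-phenylacetic acid (dicyclohexylcarbodiimide, 4-dimethylaminopyridine, CH2Cl2). The two diastereomeric esters are separated on silica or by crystallisation. The isomer 2-[(3R,5R)-5-(9-chlorononyl)-3,5-dimethyl-1,2-dioxolan-3-yl]ethyl (2S)-2-methoxy-2-phenylacetate F7 is cleaved with K2CO3 in methanol to 2-[(3R,5R)-5-(9-chlorononyl)-3,5-dimethyl-1,2-dioxolan-3-yl]ethan-1-ol F8 (single enantiomer), and silylation with t-BuPh2SiCl and imidazole gives 12.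

Step 9. E-selectivity at the new C9=C10 bond may be incomplete, and the sulfonyl carbanion may attack the O–O bond by electron transfer or substitution. The fallback sets out from 12 and 15 and comes back at 17, reversing the polarity of the olefination.
- Ring fragment: 12 is converted with KOAc and NaI in DMF at 70 °C into 9-[(3R,5R)-5-{2-[(tert-butyldiphenylsilyl)oxy]ethyl}-3,5-dimethyl-1,2-dioxolan-3-yl]nonyl acetate F9. Methanolysis with K2CO3 in MeOH gives 9-[(3R,5R)-5-{2-[(tert-butyldiphenylsilyl)oxy]ethyl}-3,5-dimethyl-1,2-dioxolan-3-yl]nonan-1-ol F10, and Dess–Martin oxidation gives 9-[(3R,5R)-5-{2-[(tert-butyldiphenylsilyl)oxy]ethyl}-3,5-dimethyl-1,2-dioxolan-3-yl]nonanal F11.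
- Dienyl fragment: 15 is reduced with NaBH4 to (2E,4E)-hepta-2,4-dien-1-ol F12, converted with PBr3 into (2E,4E)-1-bromohepta-2,4-diene F13, and heated with P(OEt)3 (Arbuzov reaction) to give diethyl [(2E,4E)-hepta-2,4-dien-1-yl]phosphonate F14.
- Coupling: Horner–Wadsworth–Emmons olefination of F11 with the anion of F14 (LiN(SiMe3)2, THF, −78 °C → rt), which is normally E-selective for allylic phosphonates, gives 17.

Further compounds

F1 | step 5 | 13-chloro-4-methyl-4-[(triethylsilyl)peroxy]tridecan-2-one (racemic) | CC(=O)CC(C)(CCCCCCCCCCl)OO[Si](CC)(CC)CC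
F2 | step 5 | 5-(9-chlorononyl)-3,5-dimethyl-1,2-dioxolan-3-ol (diastereomer mixture) | CC1(O)CC(C)(CCCCCCCCCCl)OO1
F3 | step 5 | 5-(9-chlorononyl)-3-methoxy-3,5-dimethyl-1,2-dioxolane (diastereomer mixture) | COC1(C)CC(C)(CCCCCCCCCCl)OO1
F4 | step 5 | rac-methyl 2-[(3S,5R)-5-(9-chlorononyl)-3,5-dimethyl-1,2-dioxolan-3-yl]acetate (trans racemate, one enantiomer drawn) | ClCCCCCCCCC[C@]1(C)C[C@@](C)(CC(=O)OC)OO1
F5 | step 5 | rac-2-[(3R,5R)-5-(9-chlorononyl)-3,5-dimethyl-1,2-dioxolan-3-yl]ethan-1-ol (trans racemate, one enantiomer drawn) | ClCCCCCCCCC[C@]1(C)C[C@@](C)(CCO)OO1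
F6 | step 6 | rac-2-[(3R,5R)-5-(9-chlorononyl)-3,5-dimethyl-1,2-dioxolan-3-yl]ethan-1-ol (trans racemate, one enantiomer drawn; same substance as F5) | ClCCCCCCCCC[C@]1(C)C[C@@](C)(CCO)OO1
F7 | step 6 | 2-[(3R,5R)-5-(9-chlorononyl)-3,5-dimethyl-1,2-dioxolan-3-yl]ethyl (2S)-2-methoxy-2-phenylacetate | ClCCCCCCCCC[C@]1(C)C[C@@](C)(CCOC(=O)[C@@H](OC)c2ccccc2)OO1
F8 | step 6 | 2-[(3R,5R)-5-(9-chlorononyl)-3,5-dimethyl-1,2-dioxolan-3-yl]ethan-1-ol (single enantiomer) | ClCCCCCCCCC[C@]1(C)C[C@@](C)(CCO)OO1
F9 | step 9 | 9-[(3R,5R)-5-{2-[(tert-butyldiphenylsilyl)oxy]ethyl}-3,5-dimethyl-1,2-dioxolan-3-yl]nonyl acetate | CC(=O)OCCCCCCCCC[C@]1(C)C[C@@](C)(CCO[Si](c2ccccc2)(c2ccccc2)C(C)(C)C)OO1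
F10 | step 9 | 9-[(3R,5R)-5-{2-[(tert-butyldiphenylsilyl)oxy]ethyl}-3,5-dimethyl-1,2-dioxolan-3-yl]nonan-1-ol | OCCCCCCCCC[C@]1(C)C[C@@](C)(CCO[Si](c2ccccc2)(c2ccccc2)C(C)(C)C)OO1
F11 | step 9 | 9-[(3R,5R)-5-{2-[(tert-butyldiphenylsilyl)oxy]ethyl}-3,5-dimethyl-1,2-dioxolan-3-yl]nonanal | O=CCCCCCCCC[C@]1(C)C[C@@](C)(CCO[Si](c2ccccc2)(c2ccccc2)C(C)(C)C)OO1
F12 | step 9 | (2E,4E)-hepta-2,4-dien-1-ol | CC/C=C/C=C/CO
F13 | step 9 | (2E,4E)-1-bromohepta-2,4-diene | CC/C=C/C=C/CBr
F14 | step 9 | diethyl [(2E,4E)-hepta-2,4-dien-1-yl]phosphonate | CC/C=C/C=C/CP(=O)(OCC)OCC
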